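**Assumption:** the [C@@H] centre decodes as (2S) (O1 > C1′ > C3 > H). The target is therefore (2S)-7,4′-dihydroxy-6,8,3′-triprenylflavanone, C30H36O4. Compounds 1, 4, 8 and the ligand are taken to be catalogue items.

## Retrosynthetic overview
1. Target 10 ⇒ bis-MOM ether 9 by mild acetal hydrolysis as the last step.
2. 9 ⇒ (S)-tribromoflavanone 7. All three aryl–prenyl bonds are made in one threefold Stille prenylation.
3. 7 ⇒ chromone 3 + arylboronic acid 6. This is a C2–C1′ disconnection by Rh-catalysed enantioselective 1,4-addition, which sets (2S) directly. No chalcone or oxa-Michael step is used.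
4. 3 ⇐ 7-hydroxychromone (dibromination, MOM). 6 ⇐ 2-bromo-4-iodophenol (MOM, I/Mg exchange, borylation).
5. Ring order: no ring is formed. The A/C benzopyranone is bought intact, ring B is attached as a unit, and ring C only goes from sp2 to sp3 at C2/C3.

## Route

**Step 1**
Reactants: 1, 7-hydroxy-4H-chromen-4-one
Product: 2, 6,8-dibromo-7-hydroxy-4H-chromen-4-one
Conditions: NBS (2.1 equiv), DMF, 0 °C → rt
Reagents that add atoms: N-bromosuccinimide, O=C1CCC(=O)N1Br
Why: Electrophilic aromatic bromination; C6 and C8 are the two positions ortho to the free 7-OH (also para/ortho to O1 and meta to the C4 carbonyl), so they brominate much faster than the vinylogous-ester C3.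

**Step 2**
Reactants: 2, 6,8-dibromo-7-hydroxy-4H-chromen-4-one
Product: 3, 6,8-dibromo-7-(methoxymethoxy)-4H-chromen-4-one
Conditions: MOMCl (1.5 equiv), i-Pr2NEt, CH2Cl2, 0 °C → rt
Reagents that add atoms: chloromethyl methyl ether, COCCl
Why: O-alkylation (MOM acetal formation) of an acidic phenol with a non-nucleophilic base that cannot open the chromone at C2; masking the phenol prevents a phenoxide from deactivating the enone in step 5.

**Step 3**
Reactants: 4, 2-bromo-4-iodophenol
Product: 5, 2-bromo-4-iodo-1-(methoxymethoxy)benzene
Conditions: MOMCl, i-Pr2NEt, CH2Cl2, 0 °C → rt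
Reagents that add atoms: chloromethyl methyl ether, COCCl
Why: Standard phenol MOM protection; both halogens are inert and the acidic OH is removed before metalation.

**Step 4**
Reactants: 5, 2-bromo-4-iodo-1-(methoxymethoxy)benzene
Product: 6, [3-bromo-4-(methoxymethoxy)phenyl]boronic acid
Conditions: i-PrMgCl·LiCl (1.05 equiv), THF, −20 °C; B(OMe)3, −20 °C → rt; aq NH4Cl
Reagents that add atoms: trimethyl borate, COB(OC)OC; water, O
Why: Knochel halogen–magnesium exchange is selective for C–I over C–Br, the aryl-Mg is meta to Br so it cannot form an aryne, and borate trapping with near-neutral hydrolysis gives the boronic acid with the MOM group intact.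

**Step 5 (key step)**
Reactants: 3, 6,8-dibromo-7-(methoxymethoxy)-4H-chromen-4-one; 6, [3-bromo-4-(methoxymethoxy)phenyl]boronic acid (1.8 equiv)
Product: 7, (2S)-6,8-dibromo-2-[3-bromo-4-(methoxymethoxy)phenyl]-7-(methoxymethoxy)-2,3-dihydro-4H-chromen-4-one
Conditions: [RhCl(C2H4)2]2 (2.5 mol %), (S)-MeO-F12-BIPHEP (5.5 mol %), aq KOH (10 mol %), toluene/H2O 10:1, rt; recrystallise
Reagents that add atoms: none beyond 3 and 6 (the C3–H comes from water)
Why: Hayashi–Miyaura Rh(I) asymmetric 1,4-addition, in which the aryl-Rh adds to one face of C2=C3 and the oxa-π-allyl-Rh is protonated by water at rt faster than β-aryloxide loss, with Ar–Br bonds untouched by Rh(I); the (S)-biaryl bisphosphine is chosen because its known sense on cyclohexenone ((S)-3-aryl ketone) maps spatially onto (2S)-flavanone, to be confirmed by anomalous-dispersion X-ray of 7, with the (R)-ligand available if the sense is reversed.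

**Step 6**
Reactants: 7, the (2S)-tribromoflavanone bis-MOM ether; 8, tributyl(3-methylbut-2-en-1-yl)stannane (4.5 equiv)
Product: 9, (2S)-7-(methoxymethoxy)-2-[4-(methoxymethoxy)-3-(3-methylbut-2-en-1-yl)phenyl]-6,8-bis(3-methylbut-2-en-1-yl)-2,3-dihydro-4H-chromen-4-one
Conditions: Pd(PPh3)4 (15 mol %), BHT (cat.), degassed toluene, 105 °C, sealed tube; KF/silica work-up
Reagents that add atoms: tributyl(3-methylbut-2-en-1-yl)stannane, CCCC[Sn](CCCC)(CCCC)CC=C(C)C
Why: Threefold Migita–Kosugi–Stille coupling, in which the aryl-Pd-prenyl species equilibrates (η1–η3–η1) to place Pd on the primary carbon so reductive elimination gives the linear prenylarene; the medium is base- and fluoride-free, so there is no E1cB opening of ring C and C2 stays (S), and allylstannanes do not add to the ketone without a strong Lewis acid.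

**Step 7**
Reactants: 9, the (2S)-triprenylflavanone bis-MOM ether
Product: 10, (2S)-7-hydroxy-2-[4-hydroxy-3-(3-methylbut-2-en-1-yl)phenyl]-6,8-bis(3-methylbut-2-en-1-yl)-2,3-dihydro-4H-chromen-4-one (target)
Conditions: aq HCl (about 0.3 M final), MeOH/THF, 40 °C, stop at full conversion; NaHCO3-buffered work-up kept below pH 7
Reagents that add atoms: none (only H is gained; the MOM groups leave as formaldehyde acetals)
Why: Acid-catalysed acetal hydrolysis (MOM cleavage) as routinely used on ortho-prenylphenol flavonoids, mild enough to avoid chroman formation; no base is ever present, so the retro-oxa-Michael racemisation pathway is closed.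

## Compound list
| No. | Name | SMILES | Role |
|---|---|---|---|
| 1 | 7-hydroxy-4H-chromen-4-one | O=c1ccoc2cc(O)ccc12 | starting material |
| 2 | 6,8-dibromo-7-hydroxy-4H-chromen-4-one | O=c1ccoc2c(Br)c(O)c(Br)cc12 | intermediate |
| 3 | 6,8-dibromo-7-(methoxymethoxy)-4H-chromen-4-one | COCOc1c(Br)cc2c(=O)ccoc2c1Br | intermediate |
| 4 | 2-bromo-4-iodophenol | Oc1ccc(I)cc1Br | starting material |
| 5 | 2-bromo-4-iodo-1-(methoxymethoxy)benzene | COCOc1ccc(I)cc1Br | intermediate |
| 6 | [3-bromo-4-(methoxymethoxy)phenyl]boronic acid | COCOc1ccc(B(O)O)cc1Br | intermediate |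
| 7 | (2S)-6,8-dibromo-2-[3-bromo-4-(MOMO)phenyl]-7-(MOMO)chroman-4-one | Brc1cc([C@@H]2CC(=O)c3cc(Br)c(OCOC)c(Br)c3O2)ccc1OCOC | intermediate |
| 8 | tributyl(3-methylbut-2-en-1-yl)stannane | CCCC[Sn](CCCC)(CCCC)CC=C(C)C | starting material |
| 9 | (2S)-7,4′-bis(MOMO)-6,8,3′-triprenylflavanone | CC(C)=CCc1cc([C@@H]2CC(=O)c3cc(CC=C(C)C)c(OCOC)c(CC=C(C)C)c3O2)ccc1OCOC | intermediate |
| 10 | (2S)-7,4′-dihydroxy-6,8,3′-triprenylflavanone | CC(C)=CCc1cc([C@@H]2CC(=O)c3cc(CC=C(C)C)c(O)c(CC=C(C)C)c3O2)ccc1O | target |

## Step count
- Total steps: 7
- Longest linear sequence: 5 (steps 1, 2, 5, 6, 7, or equally 3, 4, 5, 6, 7)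

## Three steps most likely to fail

1. **Step 6, threefold Stille.**
   - Risks: slow oxidative addition at the electron-rich, ortho-oxygenated bromides; hydrodebromination; linear/branched mixtures multiplied over three sites.
   - Fallback: prenylate before the stereocentre exists. Run a double Stille on achiral chromone 3, where forcing or fluoride-activated conditions are harmless. Use 4-(MOMO)-3-prenylphenylboronic acid, made from 4-bromo-2-prenylphenol by MOM protection and Li/B exchange. The Rh 1,4-addition then becomes the penultimate step.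

2. **Step 5, Rh 1,4-addition.**
   - Risks: the dibrominated aryloxide is a good leaving group, so β-elimination to chalcone could erode ee; 1,2-over-addition to the product ketone; hydroxide opening of the chromone.
   - Fallback: join 3 and 6 by Pd(II)-catalysed oxidative C2-arylation to the achiral tribromoflavone. Then set C2 by CuH-catalysed asymmetric conjugate reduction (Cu(OAc)2, chiral SEGPHOS-type ligand, silane, t-BuOH). The stereocentre then comes from hydride delivery rather than aryl delivery.

3. **Step 7, MOM removal on a tris(ortho-prenyl)phenol system.**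
   - Risks: acid-induced chroman cyclisation, MeOH or HCl addition to the prenyl groups, and slow acid racemisation.
   - Fallback: change the protecting-group timing. Cleave both MOM groups from tribromide 7, which has no alkenes, so acid is harmless there. Re-mask as silyl ethers (TBS/TIPS), run the Stille coupling, and finish with AcOH-buffered fluoride (Et3N·3HF). The prenylphenols then never see mineral acid.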